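**Retrosynthetic overview**

1. Icetexane numbering: ring A = C1–C5, C10; seven-membered ring B = C5, C6, C7, C8, C9, C20, C10; ring C = C8, C9, C11–C14. Komaroviquinone 23 ⇐ methyl ketal 21 (ketal hydrolysis, CAN oxidation of the 11,12,14-trimethoxyarene to the 11,14-quinone) ⇐ cycloadduct 18 (two temporary carbonyl groups at C1 and C20 removed by reduction and double Barton–McCombie deoxygenation).
2. Enabling feature: the oxygen bridging C7 and C10 across ring B forms an 8-oxabicyclo[3.2.1]octane (oxolane O–C7–C6–C5–C10 inside the pyran O–C7–C8–C9–C20–C10) with C7 at the carboxylic acid oxidation level. This is the retron of a six-membered carbonyl ylide (C7=O(+)–C10(−), from an aryl ester C=O and a carbene at C10) plus the C5=C6 alkene.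
3. Key disconnection 18 ⇒ diazo diketone 15: one Rh(II) operation forms C10–O (ester oxygen onto the carbenoid), then C10–C5 and C6–C7 by intramolecular [3+2] cycloaddition; all three stereocentres arise here.
4. Ring order: ring C (bought as the arene) → oxidopyrylium ring through C10–O → oxolane, ring A and ring B together → quinone last.
5. 15 ⇐ diazo transfer ⇐ 1,3-diketone 14 ⇐ hydration of ynone 12 ⇐ acid 10 (from 1,2,4-trimethoxybenzene 6) + Weinreb ynamide 5 (from methyl 3,3-dimethylpent-4-enoate 1).

Key step: step 13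

Assumption: the sense of asymmetric induction of the chiral dirhodium catalyst in step 13 cannot be assigned in advance. The route is written for the catalyst antipode that delivers the (5S,7S,10S) series; Rh2(S-TCPTTL)4 is shown, and its enantiomer is used if a first test gives the mirror-image series.

Remarks: 11 and 22 may exist partly as their ring-chain tautomers (lactol of 11, 10-hydroxy-7-ketone of 22), which react identically. 19 and 20 are expected as mixtures of carbinol epimers at C1 and C20; both centres are removed in step 16.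

**Route**

Step 1
Reactants: 1 methyl 3,3-dimethylpent-4-enoate
Product: 2 3,3-dimethylpent-4-en-1-ol
Conditions: LiAlH4, THF, 0 to 23 °C; aqueous NaOH work-up
Reagents that add atoms: none
Why: LiAlH4 reduction of the ester should give the primary alcohol while the isolated vinyl group is inert to hydride.

Step 2
Reactants: 2 3,3-dimethylpent-4-en-1-ol
Product: 3 5-iodo-3,3-dimethylpent-1-ene
Conditions: PPh3, I2, imidazole, CH2Cl2, 0 to 23 °C
Reagents that add atoms: iodine, II
Why: Appel-type iodination, in which iodide displaces the alkoxyphosphonium group at an unhindered primary carbon (SN2).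

Step 3
Reactants: 3 5-iodo-3,3-dimethylpent-1-ene
Product: 4 5,5-dimethylhept-6-en-1-yne
Conditions: lithium acetylide–ethylenediamine complex, DMSO, 10 to 23 °C
Reagents that add atoms: lithium acetylide ethylenediamine complex, [Li+].[C-]#C.NCCN
Why: SN2 alkylation of lithium acetylide by a primary iodide whose α- and β-carbons are unbranched, so substitution should outrun elimination.

Step 4
Reactants: 4 5,5-dimethylhept-6-en-1-yne
Product: 5 N-methoxy-N,6,6-trimethyloct-7-en-2-ynamide
Conditions: n-BuLi, THF, −78 °C; then ClC(O)N(OMe)Me, −78 to 0 °C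
Reagents that add atoms: N-methoxy-N-methylcarbamoyl chloride, CON(C)C(Cl)=O
Why: C-acylation of the lithium acetylide with the carbamoyl chloride is a standard entry to Weinreb ynamides.

Step 5
Reactants: 6 1,2,4-trimethoxybenzene
Product: 7 2-(2,3,6-trimethoxyphenyl)propan-2-ol
Conditions: n-BuLi, THF, 0 to 23 °C; then acetone, −78 to 23 °C; H2O
Reagents that add atoms: acetone, CC(C)=O
Why: Directed ortho-lithiation at the ring C–H flanked by two methoxy groups (the most acidic position), followed by 1,2-addition of the aryllithium to acetone.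

Step 6
Reactants: 7 2-(2,3,6-trimethoxyphenyl)propan-2-ol
Product: 8 1,2,4-trimethoxy-3-(propan-2-yl)benzene
Conditions: Et3SiH, CF3CO2H, CH2Cl2, 0 °C
Reagents that add atoms: none
Why: Ionic hydrogenation, in which the tertiary benzylic cation stabilised by the electron-rich ring is captured by hydride from the silane.

Step 7
Reactants: 8 1,2,4-trimethoxy-3-(propan-2-yl)benzene
Product: 9 1-bromo-2,4,5-trimethoxy-3-(propan-2-yl)benzene
Conditions: NBS, MeCN, 0 to 23 °C
Reagents that add atoms: N-bromosuccinimide, O=C1CCC(=O)N1Br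
Why: Electrophilic aromatic bromination should occur at the C–H that is ortho to one methoxy group and para to another (future C8), since the other C–H (future C9) has only one ortho methoxy group.

Step 8
Reactants: 9 1-bromo-2,4,5-trimethoxy-3-(propan-2-yl)benzene
Product: 10 2,4,5-trimethoxy-3-(propan-2-yl)benzoic acid
Conditions: n-BuLi, THF, −78 °C; then CO2; aq. HCl
Reagents that add atoms: carbon dioxide, O=C=O
Why: Bromine–lithium exchange followed by carboxylation of the aryllithium installs C7 at C8.

Step 9
Reactants: 10 2,4,5-trimethoxy-3-(propan-2-yl)benzoic acid; 5 N-methoxy-N,6,6-trimethyloct-7-en-2-ynamide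
Product: 11 2-(6,6-dimethyloct-7-en-2-ynoyl)-3,4,6-trimethoxy-5-(propan-2-yl)benzoic acid
Conditions: s-BuLi (2.2 equiv), TMEDA, THF, −78 °C; then 5, −78 to −40 °C; aq. HCl
Reagents that add atoms: none
Why: Carboxylate-directed ortho-lithiation of the unprotected benzoic acid removes the only ring proton (flanked by CO2Li and OMe), and the dianion is acylated by the Weinreb amide, whose chelated tetrahedral adduct prevents over-addition.

Step 10
Reactants: 11 2-(6,6-dimethyloct-7-en-2-ynoyl)-3,4,6-trimethoxy-5-(propan-2-yl)benzoic acid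
Product: 12 methyl 2-(6,6-dimethyloct-7-en-2-ynoyl)-3,4,6-trimethoxy-5-(propan-2-yl)benzoate
Conditions: MeI, KHCO3, DMF, 23 °C
Reagents that add atoms: iodomethane, CI
Why: SN2 O-methylation of the carboxylate with a weak base should give the open-chain keto ester without isomerising the ynone.

Step 11
Reactants: 12 methyl 2-(6,6-dimethyloct-7-en-2-ynoyl)-3,4,6-trimethoxy-5-(propan-2-yl)benzoate
Product: 14 methyl 2-(6,6-dimethyl-3-oxooct-7-enoyl)-3,4,6-trimethoxy-5-(propan-2-yl)benzoate, via enaminone 13 (not isolated)
Conditions: Et2NH, EtOH, 23 °C; then 1 M HCl, THF, 23 °C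
Reagents that add atoms: water, O (diethylamine, CCNCC, enters 13 and leaves again)
Why: Aza-Michael addition of the amine to the β-carbon of the ynone and hydrolysis of the resulting enaminone amount to a regioselective hydration to the 1,3-diketone, with the hindered ester untouched.

Step 12
Reactants: 14 methyl 2-(6,6-dimethyl-3-oxooct-7-enoyl)-3,4,6-trimethoxy-5-(propan-2-yl)benzoate
Product: 15 methyl 2-(2-diazo-6,6-dimethyl-3-oxooct-7-enoyl)-3,4,6-trimethoxy-5-(propan-2-yl)benzoate
Conditions: p-ABSA, Et3N, MeCN, 0 to 23 °C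
Reagents that add atoms: 4-acetamidobenzenesulfonyl azide, CC(=O)Nc1ccc(cc1)S(=O)(=O)N=[N+]=[N-]
Why: Regitz diazo transfer to the single active methylene of the 1,3-diketone.

Step 13
Reactants: 15 methyl 2-(2-diazo-6,6-dimethyl-3-oxooct-7-enoyl)-3,4,6-trimethoxy-5-(propan-2-yl)benzoate
Product: 18 (5S,7S,10S)-7,10-epoxy-7,11,12,14-tetramethoxyicetexa-8,11,13-triene-1,20-dione, via rhodium carbenoid 16 (not isolated), via carbonyl ylide 17 (not isolated)
Conditions: Rh2(S-TCPTTL)4 (1 mol %), PhCF3, 0 to 23 °C, slow addition of 15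
Reagents that add atoms: none
Why: Rh(II) extrudes N2 from 15 to give the electrophilic carbenoid 16 at C10, which is attacked by the oxygen of the neighbouring ester carbonyl (C7=O); this closes the six-membered ring O–C7–C8–C9–C20–C10 (the C10–O bond) and gives the 1-methoxy-2-benzopyrylium-4-olate 17, a carbonyl ylide with termini C7 and C10. The ylide is trapped by the tethered C5=C6 vinyl group in an intramolecular [3+2] (1,3-dipolar) cycloaddition in the fused mode, which forms C10–C5 and C7–C6 and so closes the oxolane ring (O, C7, C6, C5, C10), six-membered ring A (C10, C1–C5) and seven-membered ring B (C5–C6–C7–C8–C9–C20–C10). The closest known reaction type is the Rh(II)-catalysed cyclisation–cycloaddition cascade of diazo dicarbonyl compounds through six-membered carbonyl ylides, among them ester-derived 1-alkoxy-2-benzopyrylium-4-olates, including intramolecular trapping by unactivated tethered alkenes and enantioselective versions with chiral dirhodium carboxylates. C7 and C10 are joined suprafacially through the oxygen bridge, and C5 is fixed relative to them by the tether C1–C2–C3–C4, which spans C10 and C5 without strain only with C4 exo (syn to the oxygen bridge, H-5 anti to O-10, as in the target); the absolute configuration comes from the chiral carboxylate ligands while the ylide is still associated with rhodium. Chemoselectivity rests on the substrate: the diazo carbon carries two acyl groups and no β-hydrogen (no 1,2-H shift), the quaternary C4 removes the 1,5-C–H insertion site, the ester carbonyl is placed for six-ring ylide formation ahead of the C11 methoxy oxygen or cyclopropanation of the remote alkene, and the tether length dictates the regiochemistry of the cycloaddition.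

Step 14
Reactants: 18 (5S,7S,10S)-7,10-epoxy-7,11,12,14-tetramethoxyicetexa-8,11,13-triene-1,20-dione
Product: 19 (5S,7S,10S)-7,10-epoxy-7,11,12,14-tetramethoxyicetexa-8,11,13-triene-1,20-diol
Conditions: LiAlH4, THF, −20 to 0 °C; aqueous NaOH work-up
Reagents that add atoms: none
Why: Hydride reduction of both non-enolisable ketones should give the diol, with the methyl ketal and aryl ethers inert; the two new carbinol centres are removed later and need no control.

Step 15
Reactants: 19 (5S,7S,10S)-7,10-epoxy-7,11,12,14-tetramethoxyicetexa-8,11,13-triene-1,20-diol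
Product: 20 O,O'-[(5S,7S,10S)-7,10-epoxy-7,11,12,14-tetramethoxyicetexa-8,11,13-triene-1,20-diyl] bis(S-methyl dithiocarbonate)
Conditions: NaH, imidazole (cat.), THF, 0 to 23 °C; CS2 (excess); then MeI
Reagents that add atoms: carbon disulfide, S=C=S; iodomethane, CI
Why: Xanthate formation, in which both alkoxides are converted to xanthate salts with excess CS2 before MeI is added, so that no alkoxide meets an S-methyl xanthate.

Step 16
Reactants: 20 O,O'-[(5S,7S,10S)-7,10-epoxy-7,11,12,14-tetramethoxyicetexa-8,11,13-triene-1,20-diyl] bis(S-methyl dithiocarbonate)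
Product: 21 (5S,7S,10S)-7,10-epoxy-7,11,12,14-tetramethoxyicetexa-8,11,13-triene
Conditions: Bu3SnH, AIBN, toluene, 110 °C
Reagents that add atoms: none
Why: Double Barton–McCombie deoxygenation through a benzylic C20 radical and a secondary C1 radical; β-alkoxy radicals do not expel the C10 oxygen, and the ketal is stable under neutral radical conditions.

Step 17
Reactants: 21 (5S,7S,10S)-7,10-epoxy-7,11,12,14-tetramethoxyicetexa-8,11,13-triene
Product: 23 komaroviquinone, via hemiketal 22 (not isolated)
Conditions: 1 M HCl, MeCN, 23 °C; then CAN, MeCN–H2O, 0 °C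
Reagents that add atoms: water, O
Why: Acid hydrolysis of the aryl ketal (C7–O ionisation assisted by the methoxy group and the electron-rich ring, then re-closure of the C10-hydroxyl onto C7, whose configuration is dictated by the bridge) followed by CAN oxidative demethylation of the para-related C11 and C14 methoxy groups should give the 11,14-quinone with the C12 methoxy group retained; C5 and C10 are not touched.

**Compound list**

1 | methyl 3,3-dimethylpent-4-enoate | COC(=O)CC(C)(C)C=C | starting material
2 | 3,3-dimethylpent-4-en-1-ol | OCCC(C)(C)C=C | intermediate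
3 | 5-iodo-3,3-dimethylpent-1-ene | ICCC(C)(C)C=C | intermediate
4 | 5,5-dimethylhept-6-en-1-yne | C#CCCC(C)(C)C=C | intermediate
5 | N-methoxy-N,6,6-trimethyloct-7-en-2-ynamide | CON(C)C(=O)C#CCCC(C)(C)C=C | intermediate
6 | 1,2,4-trimethoxybenzene | COc1ccc(OC)c(OC)c1 | starting material
7 | 2-(2,3,6-trimethoxyphenyl)propan-2-ol | CC(C)(O)c1c(OC)ccc(OC)c1OC | intermediate
8 | 1,2,4-trimethoxy-3-(propan-2-yl)benzene | CC(C)c1c(OC)ccc(OC)c1OC | intermediate
9 | 1-bromo-2,4,5-trimethoxy-3-(propan-2-yl)benzene | CC(C)c1c(OC)c(Br)cc(OC)c1OC | intermediate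
10 | 2,4,5-trimethoxy-3-(propan-2-yl)benzoic acid | CC(C)c1c(OC)c(C(=O)O)cc(OC)c1OC | intermediate
11 | 2-(6,6-dimethyloct-7-en-2-ynoyl)-3,4,6-trimethoxy-5-(propan-2-yl)benzoic acid | OC(=O)c1c(OC)c(C(C)C)c(OC)c(OC)c1C(=O)C#CCCC(C)(C)C=C | intermediate
12 | methyl 2-(6,6-dimethyloct-7-en-2-ynoyl)-3,4,6-trimethoxy-5-(propan-2-yl)benzoate | COC(=O)c1c(OC)c(C(C)C)c(OC)c(OC)c1C(=O)C#CCCC(C)(C)C=C | intermediate
13 | methyl 2-[(2E)-3-(diethylamino)-6,6-dimethylocta-2,7-dienoyl]-3,4,6-trimethoxy-5-(propan-2-yl)benzoate (enaminone, E expected) | COC(=O)c1c(OC)c(C(C)C)c(OC)c(OC)c1C(=O)/C=C(\CCC(C)(C)C=C)N(CC)CC | intermediate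
14 | methyl 2-(6,6-dimethyl-3-oxooct-7-enoyl)-3,4,6-trimethoxy-5-(propan-2-yl)benzoate | COC(=O)c1c(OC)c(C(C)C)c(OC)c(OC)c1C(=O)CC(=O)CCC(C)(C)C=C | intermediate
15 | methyl 2-(2-diazo-6,6-dimethyl-3-oxooct-7-enoyl)-3,4,6-trimethoxy-5-(propan-2-yl)benzoate | COC(=O)c1c(OC)c(C(C)C)c(OC)c(OC)c1C(=O)C(=[N+]=[N-])C(=O)CCC(C)(C)C=C | intermediate
16 | rhodium carbenoid of 15 at C10 (carboxylate ligands and second Rh omitted) | COC(=O)c1c(OC)c(C(C)C)c(OC)c(OC)c1C(=O)C(=[Rh])C(=O)CCC(C)(C)C=C | intermediate
17 | 3-(4,4-dimethylhex-5-enoyl)-1,5,6,8-tetramethoxy-7-(propan-2-yl)-2-benzopyrylium-4-olate (carbonyl ylide) | COC1=[O+]C(C(=O)CCC(C)(C)C=C)=C([O-])c2c(OC)c(OC)c(C(C)C)c(OC)c12 | intermediate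
18 | (5S,7S,10S)-7,10-epoxy-7,11,12,14-tetramethoxyicetexa-8,11,13-triene-1,20-dione | COc1c(C(C)C)c(OC)c2c(C(=O)[C@@]34C(=O)CCC(C)(C)[C@@H]3C[C@]2(OC)O4)c1OC | intermediate
19 | (5S,7S,10S)-7,10-epoxy-7,11,12,14-tetramethoxyicetexa-8,11,13-triene-1,20-diol (C1/C20 epimers) | COc1c(C(C)C)c(OC)c2c(C(O)[C@@]34C(O)CCC(C)(C)[C@@H]3C[C@]2(OC)O4)c1OC | intermediate
20 | O,O'-[(5S,7S,10S)-7,10-epoxy-7,11,12,14-tetramethoxyicetexa-8,11,13-triene-1,20-diyl] bis(S-methyl dithiocarbonate) (C1/C20 epimers) | COc1c(C(C)C)c(OC)c2c(C(OC(=S)SC)[C@@]34C(OC(=S)SC)CCC(C)(C)[C@@H]3C[C@]2(OC)O4)c1OC | intermediate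
21 | (5S,7S,10S)-7,10-epoxy-7,11,12,14-tetramethoxyicetexa-8,11,13-triene | COc1c(C(C)C)c(OC)c2c(C[C@@]34CCCC(C)(C)[C@@H]3C[C@]2(OC)O4)c1OC | intermediate
22 | (5S,7S,10S)-7,10-epoxy-11,12,14-trimethoxyicetexa-8,11,13-trien-7-ol (hemiketal) | COc1c(C(C)C)c(OC)c2c(C[C@@]34CCCC(C)(C)[C@@H]3C[C@]2(O)O4)c1OC | intermediate
23 | komaroviquinone, (5S,7S,10S)-7,10-epoxy-7-hydroxy-12-methoxyicetexa-8,12-diene-11,14-dione | COC1=C(C(C)C)C(=O)C2=C(C[C@@]34CCCC(C)(C)[C@@H]3C[C@]2(O)O4)C1=O | target

**Totals**

Total step count: 17. Longest linear sequence: 13 steps (steps 5–17, from 1,2,4-trimethoxybenzene 6); the side chain (steps 1–4) joins in step 9.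

**Steps most likely to fail**

Step 13. The ylide may leave rhodium before the cycloaddition, so that the catalyst no longer controls which face of the dipole the alkene meets and the enantiomeric purity falls; part of the carbenoid may also be diverted to an oxonium ylide with the C11 methoxy oxygen. Fallback: setting out from 15, the cascade is run with achiral Rh2(OAc)4 in toluene at 40–80 °C. The relative configuration is still fixed by the tether, and the product is the racemate, that is 18 together with its enantiomer (5R,7R,10R)-7,10-epoxy-7,11,12,14-tetramethoxyicetexa-8,11,13-triene-1,20-dione F1. The enantiomers are separated by preparative chromatography on an amylose-based chiral stationary phase, and the route is rejoined at 18.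

Step 9. s-BuLi may add to the lithium carboxylate or displace the ortho methoxy group instead of removing the ring proton, and the hindered dianion may add to the ynamide in the conjugate sense. Fallback: setting out from bromide 9, bromine–lithium exchange (n-BuLi, THF, −78 °C) and trapping with methyl chloroformate give methyl 2,4,5-trimethoxy-3-(propan-2-yl)benzoate F2. Iodination of the single remaining ring position (NIS, cat. CF3CO2H, MeCN) gives methyl 2-iodo-3,4,6-trimethoxy-5-(propan-2-yl)benzoate F3. Carbonylative Sonogashira coupling of F3 with alkyne 4 (PdCl2(PPh3)2, CuI, CO 1 atm, Et3N, THF) gives ynone ester 12, where the route is rejoined. In this variant no organolithium meets a carboxylate and steps 4, 8 and 10 are not needed.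

Step 15. After the first xanthate has formed, the neighbouring alkoxide may attack it and close a cyclic thionocarbonate across the 1,3-diol, or the hindered second hydroxyl may escape thioacylation. Fallback: setting out from diol 19, the cyclisation is made the intended course with 1,1'-thiocarbonyldiimidazole and DMAP in toluene at 90 °C, giving (5S,7S,10S)-7,10-epoxy-7,11,12,14-tetramethoxyicetexa-8,11,13-triene-1,20-diyl thionocarbonate F4. Bu3SnH/AIBN in refluxing toluene should open it at the benzylic C20–O bond, and a NaOH/MeOH work-up should give (5S,7S,10S)-7,10-epoxy-7,11,12,14-tetramethoxyicetexa-8,11,13-trien-1-ol F5. Its xanthate (NaH, CS2, MeI), O-[(5S,7S,10S)-7,10-epoxy-7,11,12,14-tetramethoxyicetexa-8,11,13-trien-1-yl] S-methyl dithiocarbonate F6, is reduced with Bu3SnH/AIBN to 21, where the route is rejoined.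

**Further compounds**

F1 | step 13 | (5R,7R,10R)-7,10-epoxy-7,11,12,14-tetramethoxyicetexa-8,11,13-triene-1,20-dione (enantiomer of 18) | COc1c(C(C)C)c(OC)c2c(C(=O)[C@]34C(=O)CCC(C)(C)[C@H]3C[C@@]2(OC)O4)c1OC
F2 | step 9 | methyl 2,4,5-trimethoxy-3-(propan-2-yl)benzoate | COC(=O)c1cc(OC)c(OC)c(C(C)C)c1OC
F3 | step 9 | methyl 2-iodo-3,4,6-trimethoxy-5-(propan-2-yl)benzoate | COC(=O)c1c(I)c(OC)c(OC)c(C(C)C)c1OC
F4 | step 15 | (5S,7S,10S)-7,10-epoxy-7,11,12,14-tetramethoxyicetexa-8,11,13-triene-1,20-diyl thionocarbonate | COc1c(C(C)C)c(OC)c2c(C5[C@@]34C(OC(=S)O5)CCC(C)(C)[C@@H]3C[C@]2(OC)O4)c1OC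
F5 | step 15 | (5S,7S,10S)-7,10-epoxy-7,11,12,14-tetramethoxyicetexa-8,11,13-trien-1-ol | COc1c(C(C)C)c(OC)c2c(C[C@@]34C(O)CCC(C)(C)[C@@H]3C[C@]2(OC)O4)c1OC
F6 | step 15 | O-[(5S,7S,10S)-7,10-epoxy-7,11,12,14-tetramethoxyicetexa-8,11,13-trien-1-yl] S-methyl dithiocarbonate | COc1c(C(C)C)c(OC)c2c(C[C@@]34C(OC(=S)SC)CCC(C)(C)[C@@H]3C[C@]2(OC)O4)c1OC
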